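If a flask creeps towards a ceiling, I count what is left of the way and not what has been made.

| setting | dawn | autumn | epsilon | beta |
|---|---|---|---|---|
| L | 0.20 M | 0.20 M | 0.20 M | 0.20 M |
| D | 4 mM | 8.4 mM | 3.0 mM | 6.0 mM |
| Q | 3.4 mM | 3.4 mM | 3.4 mM | 3.4 mM |
| remark | run made earlier | run made earlier |  |  |
| time |  |  | 6.0 d | 6.0 d |

| run | time / d | E / % | L / % |
|---|---|---|---|
| dawn | 0.625 | 6.0 | 94.4 |
| dawn | 1.25 | 11.4 | 87.6 |
| dawn | 2.00 | 17.6 | 82.6 |
| dawn | 3.00 | 23.0 | 77.1 |
| dawn | 4.00 | 26.3 | 72.6 |
| autumn | 0.250 | 2.9 | 96.0 |
| autumn | 0.833 | 22.1 | 77.6 |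
| autumn | 1.67 | 31.6 | 68.5 |
| autumn | 2.50 | 33.2 | 66.3 |
| autumn | 3.00 | 33.3 | 66.7 |
| autumn | 4.00 | 34.3 | 67.2 |

(readings scatter by 0.5 percentage points)

- the average divides the monomer in chains by the number of chains begun, living and dead together
- the numbers in the tables scatter with a standard deviation of 0.5 percentage points
- the earlier runs do not show the number of chains; that part of a forecast is a guess

- which of the two ends with the longer chains by the average number of monomer units in a chain (chains begun, living or dead) ("neither" if they lie within 10 %) (epsilon / beta / neither)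
- average number of monomer units in a chain (chains begun, living or dead) at the end, epsilon
- average number of monomer units in a chain (chains begun, living or dead) at the end, beta

Autumn levels off at E 33.6 %, and I take this ceiling for dawn as well. The logarithm of the fraction of the way left then falls at 0.404 d⁻¹ in dawn and 2.09 d⁻¹ in autumn. I read each as pseudo-first-order, proportional to the chains. But autumn runs 5.17 times faster on 2.10 times the D, so I suppose that Q catches initiator in competition with L.

I set autumn's chains at c_D minus c_Q, 5.00 mM. The rates then give dawn 0.968 mM, and the balance (D charged equals chains plus Q used) leaves 10.8 % of dawn's Q. From this I define the selectivity factor 2.30 mM⁻¹, the fall in the logarithm of the fraction of Q left per unit of chains begun, at this c_L.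

Solving the balance with it, I reckon that epsilon begins 0.550 mM of chains. My rate for epsilon is 0.230 d⁻¹, so I reckon its E at 25.1 % and its length at 91.4. By the same balance I reckon that beta begins 2.61 mM and stands at the ceiling, which gives a length of 25.8. So I expect epsilon to end longer.

The forecast says epsilon, with 15 and 11, and of beta's length it says “more if Q blocks starts”.

The flask gives epsilon, with 87.8 for epsilon and 25.5 for beta, from Z of 5.86 × 10⁻⁴ M and 0.00261 M. Put into the rule, epsilon's Z gives 26.0 % of Q left, and the flask holds 29.0 %.

    J + Q → G (k = 670 M⁻¹ h⁻¹)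
    E + Z → L + Z, rate k2*[Z] as long as [E] is above zero (k = 2.40 h⁻¹)
    D → J (k = 0.260 h⁻¹)
    L + J → Z + E (k = 1.60 M⁻¹ h⁻¹)
    L + Z → E + Z, rate k5*[Z]*[L] (k = 18.0 M⁻¹ h⁻¹)

The neighbouring flask is beta with L at 0.50 M. I scale the factor down to 0.920 mM⁻¹, which gives Z 2.85 mM, Q left 7.27 %, and, with c_L at 0.133 M, length 129. The flask gives 0.00285 M, 7.3 % and 129.

The numbers in the tables were computed with constants of no real substance; the scatter is artificial.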